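The data are simulated for substances that don't exist; noise was put on by code.

The constant to carry into this repeat is a drain rate, and the grey run lets you read it before you start.

| flask | starting material | protic impurity | catalyst | remark | time |
|---|---|---|---|---|---|
| grey | 0.50 M | 0.30 M | 2.1 mol% | run made earlier |  |
| flask | 0.50 M | 0.150 M | 2.1 mol% |  | 30 min |

grey run (percent of the starting material charged)

| time / min | target / % | isomer of the product / % | starting material / % |
|---|---|---|---|
| 0.667 | 11.6 | 12.8 | 35.0 |
| 1.50 | 12.9 | 18.0 | 18.1 |
| 4.00 | 7.1 | 29.0 | 8.8 |
| 10.0 | 1.9 | 37.3 | 2.1 |

(readings scatter by 0.5 percentage points)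

- no earlier run changes the charge of protic impurity; that part of a forecast is a guess

- ratio of target to isomer of the product at 1.5 s
- ratio of target to isomer of the product at 30 min

Take the grey run's rungs in order of time. By the first reading, at 0.667 min, starting material is down to 35.0%, and target and isomer stand at a ratio of 0.906. That ratio has fallen to 0.717 at 1.50 min. Run backwards, it gives me about 1.09 as a rough guess for the grey run at 1.5 s, which no reading reaches, and for your flask that number is a further guess.

Next comes the gap in the balance: 58.7% at 10.0 min, against an impurity charge of 60.0% of the starting material. Your flask charges 30.0%.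

Last comes the tail. Between 4.00 min and 10.0 min, target plus starting material, the pool, falls from 15.9% to 4.00%, which is 0.230 min⁻¹. Isomer takes 69.7% of that loss. Their product is κ, the pseudo-first-order rate at which the pool becomes isomer at this catalyst concentration: 0.160 min⁻¹, a reading with a half-life of 4.33 min.

Once the gap stops growing, as I assume it does near the impurity charge, I let c(target)/c(isomer) fall with κ. Starting from the grey ratio of 0.0509 at 10.0 min, which for your flask is a guess, I reach 0.00206 at 30 min.

The forecast says 0.9 and 0.001, holding that “the impurity probably consumes starting material stoichiometrically to an unseen by-product”.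

The flask gives 3.01 at 1.5 s and 0.00170 at 30 min.

    starting material ⇌ other conformer (K = 0.0366, k = 0.0211 s⁻¹)
    starting material + catalyst ⇌ catalyst + target (K = 0.581, k = 0.633 M⁻¹ s⁻¹)
    catalyst + other conformer → catalyst + isomer of the product (k = 18.6 M⁻¹ s⁻¹)
    starting material + protic impurity → quenched substrate (k = 0.0980 M⁻¹ s⁻¹)
    2 starting material → homo dimer (k = 5.34 × 10⁻⁵ M⁻¹ s⁻¹)

At 15.0 min this flask holds 1.72% target and 65.9% isomer, and κ, read from the grey run, reckons that ratio on to 0.00237 at 30 min. The neighbour flask at 0.30 M has the same loading, so its catalyst concentration is lower, and it holds 0.500 equiv of impurity; if κ scales with catalyst concentration, it becomes 0.0963 min⁻¹. From the grey ratio at 10.0 min, again a guess, that reckons 0.00742, and the neighbour flask gives 0.00853.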